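**Retrosynthetic overview**
- Target 24 comes from protected (2S)-flavanone 23 by one acidic methanolysis that removes the two ring B acetates, the two ring A MOM ethers and the silyl ether.
- Ring C is the only ring formed and is cut at the C4–C4a aryl ketone bond. This rests on the fact that C8 of ring A carries the side chain, so C4a is the only free position ortho to O1, and on the O1–C2 benzylic aryl ether, which holds the C2 stereocentre before ring closure. 23 comes from acid 21 by intramolecular Friedel–Crafts acylation.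
- The O1–C2 ether of 21 is cut to ring A phenol 12 and ring B (R)-β-hydroxy allyl ester 19, joined by Mitsunobu inversion (R to S).
- Phenol 12: tris-MOM phloroglucinol is lithiated and added to the trans-prenylated (S)-β-methyl-γ-butyrolactone 5; one ortho MOM is removed by chelation and the ortho-hydroxyaryl ketone is reduced to CH2.
- Ester 19: 2,4-diacetoxybenzoic acid is taken to the allyl β-keto ester through its acyl Meldrum's acid under base-free conditions, then reduced by asymmetric transfer hydrogenation.

Key step: step 13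

Assumption: (S)-4-methyldihydrofuran-2(3H)-one 3 is taken as a purchasable enantiopure lactone, and ring B is built from 2,4-dihydroxybenzoic acid because an ortho-acetoxy aryl ketone or keto ester would undergo acyl transfer under any base-mediated Claisen condensation or hot acidic alcohol.

**Route**

Step 1
Reactants: 1 phloroglucinol
Product: 2 1,3,5-tris(methoxymethoxy)benzene
Conditions: NaH, MOMCl, DMF, 0 °C → rt
Reagents that add atoms: chloromethyl methyl ether, COCCl
Why: Williamson O-alkylation of the trisodium phenoxide with a hard chloromethyl ether should give the tris-acetal, whose MOM groups later direct lithiation and keep ring A electron-rich.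

Step 2
Reactants: 3 (S)-4-methyldihydrofuran-2(3H)-one; 4 prenyl bromide
Product: 5 (3S,4S)-4-methyl-3-(3-methylbut-2-en-1-yl)dihydrofuran-2(3H)-one (trans)
Conditions: LiN(i-Pr)2, THF, −78 °C; then 4, −78 → −40 °C
Reagents that add atoms: none
Why: Lithium enolate alkylation of a β-substituted γ-butyrolactone, in which prenyl bromide should approach the enolate face anti to the C4 methyl group, so the new C3 centre is set trans (3S) by substrate control.

Step 3
Reactants: 2 1,3,5-tris(methoxymethoxy)benzene; 5 trans-lactone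
Product: 7 (2S,3S)-4-hydroxy-3-methyl-2-(3-methylbut-2-en-1-yl)-1-[2,4,6-tris(methoxymethoxy)phenyl]butan-1-one, via 2,4,6-tris(methoxymethoxy)phenyllithium 6 (not isolated)
Conditions: n-BuLi, THF, 0 °C; then 5, −78 → −40 °C; aq. NH4Cl
Reagents that add atoms: none
Why: Directed ortho-lithiation between two MOM ethers (all three ring positions are equivalent) followed by acyl addition to the lactone carbonyl should stop at the ketone, because the lithium hemiketal and the two ortho substituents block a second addition; the two stereocentres are not touched.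

Step 4
Reactants: 7 hydroxy ketone
Product: 8 (2S,3S)-4-[(tert-butyldimethylsilyl)oxy]-3-methyl-2-(3-methylbut-2-en-1-yl)-1-[2,4,6-tris(methoxymethoxy)phenyl]butan-1-one
Conditions: TBSCl, imidazole, DMF, 0 °C → rt
Reagents that add atoms: tert-butyldimethylsilyl chloride, CC(C)(C)[Si](C)(C)Cl
Why: Standard imidazole-mediated silylation of the primary alcohol, which also fixes the open-chain ketone form and removes the nucleophile that could later trap the quinone methide or compete in the Mitsunobu reaction.

Step 5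
Reactants: 8 silyl ether ketone
Product: 9 (2S,3S)-4-[(tert-butyldimethylsilyl)oxy]-1-[2-hydroxy-4,6-bis(methoxymethoxy)phenyl]-3-methyl-2-(3-methylbut-2-en-1-yl)butan-1-one
Conditions: MgBr2·OEt2, Et2O/CH2Cl2, 0 °C → rt
Reagents that add atoms: none
Why: Chelation-controlled acetal cleavage, in which magnesium held between the ketone oxygen and one ortho MOM oxygen activates only that acetal toward bromide (the known ortho-selective dealkylation of aryl ketones), while the para MOM and the silyl ether lack the chelate.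

Step 6
Reactants: 9 ortho-hydroxyaryl ketone
Product: 12 2-[(2R,3S)-4-[(tert-butyldimethylsilyl)oxy]-3-methyl-2-(3-methylbut-2-en-1-yl)butyl]-3,5-bis(methoxymethoxy)phenol, via aryl ethyl carbonate 10 (not isolated), via ortho-quinone methide 11 (not isolated)
Conditions: ClCO2Et, Et3N, THF, 0 °C; then NaBH4, THF/H2O, 0 °C → rt
Reagents that add atoms: none
Why: Reductive deoxygenation of an ortho-hydroxyaryl ketone through its carbonate: hydride reduces the ketone, the carbonate moves to the benzylic alkoxide and leaves, and the ortho-quinone methide takes a second hydride at the exocyclic carbon under non-acidic conditions that should leave the adjacent stereocentre, the MOM groups, the silyl ether and the alkene alone.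

Step 7
Reactants: 13 2,4-dihydroxybenzoic acid
Product: 14 2,4-diacetoxybenzoic acid
Conditions: Ac2O, H2SO4 (cat.), 60 °C; then H2O
Reagents that add atoms: acetic anhydride, CC(=O)OC(C)=O
Why: Acid-catalysed acetylation of both phenols (the aspirin-type esterification), with any mixed anhydride at the carboxyl group hydrolysed on aqueous work-up.

Step 8
Reactants: 14 2,4-diacetoxybenzoic acid; 15 Meldrum's acid
Product: 17 5-[(2,4-diacetoxyphenyl)(hydroxy)methylidene]-2,2-dimethyl-1,3-dioxane-4,6-dione, via 2,4-diacetoxybenzoyl chloride 16 (not isolated)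
Conditions: (COCl)2, DMF (cat.), CH2Cl2, rt; then 15, pyridine, CH2Cl2, 0 °C → rt
Reagents that add atoms: none
Why: Acid chloride formation followed by C-acylation of Meldrum's acid under pyridine, a base too weak to trigger acyl transfer from the ortho acetate.

Step 9
Reactants: 17 acyl Meldrum's acid
Product: 18 allyl 3-(2,4-diacetoxyphenyl)-3-oxopropanoate
Conditions: allyl alcohol, toluene, 85 °C
Reagents that add atoms: allyl alcohol, C=CCO
Why: Thermal cycloreversion of the acyl Meldrum's acid to an aroylketene that is trapped by allyl alcohol should give the β-keto ester without any base.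

Step 10
Reactants: 18 allyl β-keto ester
Product: 19 allyl (3R)-3-(2,4-diacetoxyphenyl)-3-hydroxypropanoate
Conditions: RuCl[(R,R)-TsDPEN](p-cymene) (1 mol %), HCO2H/Et3N (5:2), EtOAc, 25 °C
Reagents that add atoms: none
Why: Noyori-type asymmetric transfer hydrogenation of an aryl ketone, in which the (R,R)-catalyst should deliver hydride to the face that gives the (R)-benzylic carbinol (the sense found for aryl ketones and aroylacetates), in a formic acid buffer that spares the allyl ester and limits acetyl migration; 19 is used at once.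

Step 11
Reactants: 12 ring A phenol; 19 (R)-β-hydroxy allyl ester
Product: 20 allyl (3S)-3-{2-[(2R,3S)-4-[(tert-butyldimethylsilyl)oxy]-3-methyl-2-(3-methylbut-2-en-1-yl)butyl]-3,5-bis(methoxymethoxy)phenoxy}-3-(2,4-diacetoxyphenyl)propanoate
Conditions: PPh3, DIAD, toluene, 0 °C → rt
Reagents that add atoms: none
Why: Mitsunobu etherification, in which the phenoxide displaces the oxyphosphonium group of the secondary benzylic alcohol in an SN2 reaction, so the (R)-carbinol is inverted to the (S)-ether that becomes C2.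

Step 12
Reactants: 20 allyl ester
Product: 21 (3S)-3-{2-[(2R,3S)-4-[(tert-butyldimethylsilyl)oxy]-3-methyl-2-(3-methylbut-2-en-1-yl)butyl]-3,5-bis(methoxymethoxy)phenoxy}-3-(2,4-diacetoxyphenyl)propanoic acid
Conditions: Pd(PPh3)4 (5 mol %), PhSiH3, CH2Cl2, rt
Reagents that add atoms: none
Why: Tsuji–Trost deallylation, in which zerovalent palladium ionises the allyl ester and the silane reduces the allyl fragment to propene, under neutral conditions that avoid hydroxide (which would cleave the acetates and eliminate the β-aryloxy group).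

Step 13
Reactants: 21 3-aryl-3-aryloxypropanoic acid
Product: 23 (2S)-2-(2,4-diacetoxyphenyl)-8-[(2R,3S)-4-[(tert-butyldimethylsilyl)oxy]-3-methyl-2-(3-methylbut-2-en-1-yl)butyl]-5,7-bis(methoxymethoxy)chroman-4-one, via acid chloride 22 (not isolated)
Conditions: 1-chloro-N,N,2-trimethylprop-1-en-1-amine, CH2Cl2, 0 °C; then AgOTf, 2,6-di-tert-butyl-4-methylpyridine, CH2Cl2, −78 → −20 °C
Reagents that add atoms: none
Why: The acid is turned under neutral conditions into acid chloride 22, which AgOTf ionises to an acyl triflate or acylium ion that is attacked by C4a of ring A (ortho to O1 and to the C5 MOM ether, para to the C7 MOM ether), and the Wheland intermediate gives its proton to the hindered pyridine. The closest known reaction type is the intramolecular Friedel–Crafts acylation of 3-aryloxy-3-arylpropanoic acids to 2-arylchroman-4-ones. Ring C closes as a six-membered ring by attack of the arene carbon on the exocyclic acyl carbon (6-exo with respect to the C=O), which forms the C4–C4a bond. No stereocentre is formed; C2, set in step 11, is carried through. The step needs regioselectivity, secured because C8 is alkylated and C6 cannot reach the acyl carbon, and it needs the C2–O1 bond not to ionise, secured because the acetates turn the two strongly donating oxygens of ring B into weak donors and because the very nucleophilic ring A allows a buffered low-temperature activation. The same buffer should protect the MOM acetals, the silyl ether and the prenyl alkene from triflic acid.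

Step 14
Reactants: 23 protected flavanone
Product: 24 (2S)-2-(2,4-dihydroxyphenyl)-5,7-dihydroxy-8-[(2R,3S)-4-hydroxy-3-methyl-2-(3-methylbut-2-en-1-yl)butyl]chroman-4-one (CNP0262638.1)
Conditions: HCl (1 M) in MeOH, 0 → 35 °C
Reagents that add atoms: none
Why: Acid-catalysed methanolysis should remove the MOM groups by acetal exchange, the aryl acetates by transesterification and the primary silyl ether by solvolysis in one operation, without the basic conditions that open ring C and racemise C2, and the alkene cannot cyclise onto a phenol through a favourable ring size.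

**Compound list**
1 | phloroglucinol | Oc1cc(O)cc(O)c1 | starting material
2 | 1,3,5-tris(methoxymethoxy)benzene | COCOc1cc(OCOC)cc(OCOC)c1 | intermediate
3 | (S)-4-methyldihydrofuran-2(3H)-one | O=C1C[C@H](C)CO1 | starting material
4 | prenyl bromide (1-bromo-3-methylbut-2-ene) | CC(C)=CCBr | starting material
5 | (3S,4S)-4-methyl-3-(3-methylbut-2-en-1-yl)dihydrofuran-2(3H)-one | CC(C)=CC[C@@H]1C(=O)OC[C@H]1C | intermediate
6 | 2,4,6-tris(methoxymethoxy)phenyllithium | COCOc1cc(OCOC)c([Li])c(OCOC)c1 | intermediate (not isolated)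
7 | (2S,3S)-4-hydroxy-3-methyl-2-(3-methylbut-2-en-1-yl)-1-[2,4,6-tris(methoxymethoxy)phenyl]butan-1-one | CC(C)=CC[C@H](C(=O)c1c(OCOC)cc(OCOC)cc1OCOC)[C@H](C)CO | intermediate
8 | (2S,3S)-4-[(tert-butyldimethylsilyl)oxy]-3-methyl-2-(3-methylbut-2-en-1-yl)-1-[2,4,6-tris(methoxymethoxy)phenyl]butan-1-one | CC(C)=CC[C@H](C(=O)c1c(OCOC)cc(OCOC)cc1OCOC)[C@H](C)CO[Si](C)(C)C(C)(C)C | intermediate
9 | (2S,3S)-4-[(tert-butyldimethylsilyl)oxy]-1-[2-hydroxy-4,6-bis(methoxymethoxy)phenyl]-3-methyl-2-(3-methylbut-2-en-1-yl)butan-1-one | CC(C)=CC[C@H](C(=O)c1c(O)cc(OCOC)cc1OCOC)[C@H](C)CO[Si](C)(C)C(C)(C)C | intermediate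
10 | ethyl carbonate of phenol 9 | CC(C)=CC[C@H](C(=O)c1c(OC(=O)OCC)cc(OCOC)cc1OCOC)[C@H](C)CO[Si](C)(C)C(C)(C)C | intermediate (not isolated)
11 | ortho-quinone methide, 6-alkylidene-3,5-bis(methoxymethoxy)cyclohexa-2,4-dien-1-one bearing the silylated side chain | CC(C)=CC[C@H](C=C1C(=O)C=C(OCOC)C=C1OCOC)[C@H](C)CO[Si](C)(C)C(C)(C)C | intermediate (not isolated)
12 | 2-[(2R,3S)-4-[(tert-butyldimethylsilyl)oxy]-3-methyl-2-(3-methylbut-2-en-1-yl)butyl]-3,5-bis(methoxymethoxy)phenol | CC(C)=CC[C@H](Cc1c(O)cc(OCOC)cc1OCOC)[C@H](C)CO[Si](C)(C)C(C)(C)C | intermediate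
13 | 2,4-dihydroxybenzoic acid | OC(=O)c1ccc(O)cc1O | starting material
14 | 2,4-diacetoxybenzoic acid | CC(=O)Oc1ccc(C(O)=O)c(OC(C)=O)c1 | intermediate
15 | Meldrum's acid (2,2-dimethyl-1,3-dioxane-4,6-dione) | CC1(C)OC(=O)CC(=O)O1 | starting material
16 | 2,4-diacetoxybenzoyl chloride | CC(=O)Oc1ccc(C(Cl)=O)c(OC(C)=O)c1 | intermediate (not isolated)
17 | 5-[(2,4-diacetoxyphenyl)(hydroxy)methylidene]-2,2-dimethyl-1,3-dioxane-4,6-dione | CC(=O)Oc1ccc(C(O)=C2C(=O)OC(C)(C)OC2=O)c(OC(C)=O)c1 | intermediate
18 | allyl 3-(2,4-diacetoxyphenyl)-3-oxopropanoate | C=CCOC(=O)CC(=O)c1ccc(OC(C)=O)cc1OC(C)=O | intermediate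
19 | allyl (3R)-3-(2,4-diacetoxyphenyl)-3-hydroxypropanoate | C=CCOC(=O)C[C@@H](O)c1ccc(OC(C)=O)cc1OC(C)=O | intermediate
20 | allyl (3S)-3-{2-[(2R,3S)-4-[(tert-butyldimethylsilyl)oxy]-3-methyl-2-(3-methylbut-2-en-1-yl)butyl]-3,5-bis(methoxymethoxy)phenoxy}-3-(2,4-diacetoxyphenyl)propanoate | CC(C)=CC[C@H](Cc1c(OCOC)cc(OCOC)cc1O[C@H](c1ccc(OC(C)=O)cc1OC(C)=O)CC(=O)OCC=C)[C@H](C)CO[Si](C)(C)C(C)(C)C | intermediate
21 | (3S)-3-{2-[(2R,3S)-4-[(tert-butyldimethylsilyl)oxy]-3-methyl-2-(3-methylbut-2-en-1-yl)butyl]-3,5-bis(methoxymethoxy)phenoxy}-3-(2,4-diacetoxyphenyl)propanoic acid | CC(C)=CC[C@H](Cc1c(OCOC)cc(OCOC)cc1O[C@H](c1ccc(OC(C)=O)cc1OC(C)=O)CC(O)=O)[C@H](C)CO[Si](C)(C)C(C)(C)C | intermediate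
22 | acid chloride of 21 | CC(C)=CC[C@H](Cc1c(OCOC)cc(OCOC)cc1O[C@H](c1ccc(OC(C)=O)cc1OC(C)=O)CC(Cl)=O)[C@H](C)CO[Si](C)(C)C(C)(C)C | intermediate (not isolated)
23 | (2S)-2-(2,4-diacetoxyphenyl)-8-[(2R,3S)-4-[(tert-butyldimethylsilyl)oxy]-3-methyl-2-(3-methylbut-2-en-1-yl)butyl]-5,7-bis(methoxymethoxy)chroman-4-one | CC(C)=CC[C@H](Cc1c(OCOC)cc(OCOC)c2c1O[C@H](c1ccc(OC(C)=O)cc1OC(C)=O)CC2=O)[C@H](C)CO[Si](C)(C)C(C)(C)C | intermediate
24 | (2S)-2-(2,4-dihydroxyphenyl)-5,7-dihydroxy-8-[(2R,3S)-4-hydroxy-3-methyl-2-(3-methylbut-2-en-1-yl)butyl]chroman-4-one | CC(C)=CC[C@H](Cc1c(O)cc(O)c2c1O[C@H](c1ccc(O)cc1O)CC2=O)[C@H](C)CO | target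

**Step count and risk**
Total steps: 14. Longest linear sequence: 9 steps (step 2 or 1, then 3, 4, 5, 6, 11, 12, 13, 14).

Steps most likely to fail:

Step 13 (key step). The benzylic C2–O1 bond may ionise under the electrophilic activation, which would scramble C2 or cleave the ether. Triflic acid that escapes the buffer may remove MOM groups or add to the prenyl alkene. The ortho-acetoxy oxygen of ring B may attack the acylium carbon and lactonise with loss of acetyl. The fallback forms the C4–C4a bond before the O1–C2 bond, sets out from phenol 12 and comes back at 23. Phenol 12 would be formylated at its only free ortho position (MgCl2, Et3N, paraformaldehyde, MeCN, reflux) to the salicylaldehyde F1. MeMgBr would give the benzylic carbinol F2 and MnO2 the ortho-hydroxyacetophenone F3. A boron aldol reaction (Ipc2BCl, Et3N, −78 °C, the reagent enantiomer chosen to give the 3R carbinol) with 2,4-diacetoxybenzaldehyde F4 (from 2,4-dihydroxybenzaldehyde, Ac2O, pyridine) would give the β-hydroxy ketone F5. An intramolecular Mitsunobu reaction (PPh3, DIAD; 6-exo-tet, inversion) would then close the O1–C2 bond and return to 23 without any acylium chemistry.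

Step 11. The activated β-hydroxy ester may eliminate to the cinnamate, the ortho acetate may participate or migrate and erode the inversion, and displacement by the ortho-substituted phenol may be slow. The fallback avoids phosphonium activation, sets out from 19 and 12 and comes back at acid 21. Ester 19 would be deallylated (Pd(PPh3)4, PhSiH3) to the (3R)-hydroxy acid F6 and lactonised through carboxyl activation (PhSO2Cl, pyridine, 0 °C, retention at the carbinol carbon) to the (4R)-β-lactone F7. The sodium phenoxide of 12 (NaH, THF/DMF, 0 °C) would open the lactone at the benzylic carbon by alkyl–oxygen cleavage with inversion, which gives 21 directly and also saves step 12. Any acetyl scrambling would be repaired with Ac2O and pyridine.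

Step 3. The hindered aryllithium may deprotonate the α-branched lactone instead of adding, which gives low conversion and epimerisation at C3. The fallback uses a more electrophilic, non-enolising partner, sets out from lactone 5 and comes back at ketone 8. Lactone 5 would be opened with MeNH(OMe)·HCl and AlMe3 to the hydroxy Weinreb amide F8, silylated (TBSCl, imidazole) to the silyl ether F9 and reduced with i-Bu2AlH at −78 °C to the aldehyde F10. Aryllithium 6 would add at −78 °C to give the benzylic carbinol F11 (both epimers at the carbinol carbon), and Dess–Martin oxidation would return to 8.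

Further compounds
F1 | step 13 | 3-[(2R,3S)-4-[(tert-butyldimethylsilyl)oxy]-3-methyl-2-(3-methylbut-2-en-1-yl)butyl]-2-hydroxy-4,6-bis(methoxymethoxy)benzaldehyde | CC(C)=CC[C@H](Cc1c(O)c(C=O)c(OCOC)cc1OCOC)[C@H](C)CO[Si](C)(C)C(C)(C)C
F2 | step 13 | 1-{3-[(2R,3S)-4-[(tert-butyldimethylsilyl)oxy]-3-methyl-2-(3-methylbut-2-en-1-yl)butyl]-2-hydroxy-4,6-bis(methoxymethoxy)phenyl}ethanol (carbinol epimers) | CC(C)=CC[C@H](Cc1c(O)c(C(C)O)c(OCOC)cc1OCOC)[C@H](C)CO[Si](C)(C)C(C)(C)C
F3 | step 13 | 1-{3-[(2R,3S)-4-[(tert-butyldimethylsilyl)oxy]-3-methyl-2-(3-methylbut-2-en-1-yl)butyl]-2-hydroxy-4,6-bis(methoxymethoxy)phenyl}ethanone | CC(C)=CC[C@H](Cc1c(O)c(C(C)=O)c(OCOC)cc1OCOC)[C@H](C)CO[Si](C)(C)C(C)(C)C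
F4 | step 13 | 2,4-diacetoxybenzaldehyde | CC(=O)Oc1ccc(C=O)c(OC(C)=O)c1
F5 | step 13 | (3R)-1-{3-[(2R,3S)-4-[(tert-butyldimethylsilyl)oxy]-3-methyl-2-(3-methylbut-2-en-1-yl)butyl]-2-hydroxy-4,6-bis(methoxymethoxy)phenyl}-3-(2,4-diacetoxyphenyl)-3-hydroxypropan-1-one | CC(C)=CC[C@H](Cc1c(O)c(C(=O)C[C@@H](O)c2ccc(OC(C)=O)cc2OC(C)=O)c(OCOC)cc1OCOC)[C@H](C)CO[Si](C)(C)C(C)(C)C
F6 | step 11 | (3R)-3-(2,4-diacetoxyphenyl)-3-hydroxypropanoic acid | OC(=O)C[C@@H](O)c1ccc(OC(C)=O)cc1OC(C)=O
F7 | step 11 | (4R)-4-(2,4-diacetoxyphenyl)oxetan-2-one | O=C1C[C@H](c2ccc(OC(C)=O)cc2OC(C)=O)O1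
F8 | step 3 | (2S,3S)-4-hydroxy-N-methoxy-N,3-dimethyl-2-(3-methylbut-2-en-1-yl)butanamide | CC(C)=CC[C@H](C(=O)N(C)OC)[C@H](C)CO
F9 | step 3 | (2S,3S)-4-[(tert-butyldimethylsilyl)oxy]-N-methoxy-N,3-dimethyl-2-(3-methylbut-2-en-1-yl)butanamide | CC(C)=CC[C@H](C(=O)N(C)OC)[C@H](C)CO[Si](C)(C)C(C)(C)C
F10 | step 3 | (2S,3S)-4-[(tert-butyldimethylsilyl)oxy]-3-methyl-2-(3-methylbut-2-en-1-yl)butanal | CC(C)=CC[C@H](C=O)[C@H](C)CO[Si](C)(C)C(C)(C)C
F11 | step 3 | (2S,3S)-4-[(tert-butyldimethylsilyl)oxy]-3-methyl-2-(3-methylbut-2-en-1-yl)-1-[2,4,6-tris(methoxymethoxy)phenyl]butan-1-ol (carbinol epimers) | CC(C)=CC[C@H](C(O)c1c(OCOC)cc(OCOC)cc1OCOC)[C@H](C)CO[Si](C)(C)C(C)(C)C
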